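**Remarks on the chemistry**

- Germacrane numbering is used throughout: ring C1–C10, lactone carbons C11 (=C13) and C12, C14 on C10, C15 on C4. The target is (6R,7S,8S,9S); both ring olefins are cis within the ring, although each is E by CIP.
- C6 is S in alkynol 30 and R in target 39 with no change in geometry, because the CIP ranking of C5 and C7 inverts when the alkyne becomes the olefin; the structures are otherwise consistent and need no correction.
- The oxan-2-yl (THP) acetal carbon in 9, 11–18 and 23–25 is an inconsequential epimer mixture and is left undefined.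
- C8 carries TBS rather than TES so that the THP group on O6 can be removed in its presence.

## Structural features

The target is a germacranolide: a ten-membered carbocycle (C1–C10) trans-fused at C6/C7 to an α-methylene-γ-butyrolactone (O6–C12(=O)–C11(=C13)–C7). The ring holds two trisubstituted, ring-cis olefins: C1=C10, which carries the formyl carbon C14, and C4=C5, which carries the hydroxymethyl carbon C15. Four contiguous stereocentres run from C6 (lactone oxygen) through C7 (ring fusion) and C8 (methacrylate) to C9 (methoxy); C8/C9 form a threo diol pattern differentiated as ester and methyl ether. The fragile groups are the methylene lactone and the methacrylate (Michael acceptors, and esters able to migrate between O6 and O8), the enal and the free allylic alcohol. C14 and C15 are both allylic CH2–O carbons that must end at different oxidation levels. The real difficulty is the medium ring with two cis olefins flanking four adjacent stereocentres, two of them at the lactone fusion. The key step exploits the C6 carbinol next to C7 carrying the C11(=C13)–C12 propenyl unit. This homoallylic alcohol is the retron of a [2,3]-Wittig shift of an ether in which O6 is bonded to C13; a C4≡C5 alkyne acidifies C6–H and is the latent C4=C5 olefin.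

## Logic of the disconnections

**39 to 38.** The C4–C15 bond is cut, leaving iodine on C4. The hydroxymethyl group then enters last, so C15–OH needs no protecting group and never competes with C14–OH in an oxidation. The forward step must be a neutral palladium-catalysed hydroxymethyl transfer that tolerates the enal, the methacrylate and the methylene lactone.

**38 to 35 (through 37 and 36).** The C8–O acyl bond is cut, C14 returns from aldehyde to alcohol, and both hydroxyls are re-silylated. One fluoride step then frees both, and an allylic-selective oxidant distinguishes C14–OH from the non-allylic C8–OH. The acylation must not provoke lactone migration to O8.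

**35 to 30 (through 34, 32 and 31).** The lactone C12–O6 bond is opened with C12 back at the PMB-protected alcohol level, iodine on C4 is exchanged for silicon, and H–Si is removed across C4=C5 to give the alkyne. Syn addition to a cycloalkyne must give the ring-cis olefin, and the free C6 hydroxyl directs silicon to C4. The forward steps require exclusive distal silylation and lactonisation onto O6 only, which is why O8 stays silylated.

**30 to 28 (key).** The C6–C7 bond is cut and O6 is joined to C13. This turns the ten-membered ring into a thirteen-membered ether and turns C6 and C7 into a prochiral CH2 and an sp2 CH. The forward shift must find the E olefin at C7=C11, deprotonate only C6, and attack one face of C7.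

**28 to 26.** The C6–O bond of the ring ether is cut to a C6 hydroxyl and a C13 chloride on one chain. The forward step is a high-dilution SN2 closure, and O6 needs a temporary group orthogonal to all the others.

**26 to 18 and 21 (through 25, 24 and 23).** The C13 chloride comes from the alcohol and that from an ester; the C7=C11 bond is then cut. The olefination reagent must carry C12 as an alkoxymethyl branch (a plain phosphonoacetate would lack this carbon) and must put the ester, the future C13, trans to C8. The aldehyde partner is base-sensitive, since C9–OMe is β to the carbonyl.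

**18 to 8 and 14 (through 17 and 16).** The C1=C10 bond is cut to a C10 ketone and a C1 phosphonium salt holding C1–C6. The forward olefination must place the chain cis to C9; C14 is therefore protected as a bulky silyl ether while C9 carries the directing methoxy group.

**8 to 5 (through 7 and 6).** The C10–C14 bond is cut. A silyloxymethyl carbanion is not available, so C14 is added by non-basic methylenation of the C10 ester and oxidation of the resulting enol ether.

**5 to 1 (through 4 and 3).** C7–C10 with both stereocentres come from 1. Mono-methylation of the C2-symmetric diol differentiates the oxygens, and reduction directed by the remaining hydroxyl differentiates the two ester termini.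

**14 to 9 and 10 (through 12); 21 to 19.** The C3–C4 bond is cut to an acetylide and a 1,3-dihalide; the acrylate reagent comes from the parent phosphonate and formaldehyde.

## Other disconnections considered

**Alternative 1:** The cut is the reverse of a transannular bond: C5 is joined to C9, turning the ten-membered ring into a bicyclo[5.3.0]decene with a C9 tertiary hydroxyl and a spiro-epoxide at C4/C15. KH with 18-crown-6 would form the C9 alkoxide; the C5–C9 bond would break as C4=C5 forms and the epoxide opens, releasing the C9 enone A1 with C15–OH free.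
- In favour: no medium-ring closure is needed. Both olefin geometries are dictated by the bicycle (C1=C10 lies in the seven-membered ring; C4=C5 follows from the anti-periplanar C5–C9 and C4–O bonds). C15 arrives oxygenated and distinct from C14. On olefin geometry and on C15 this alternative is the better of the two.
- Against: the substrate needs C6–C8 on a cyclopentane plus correctly related centres at C4, C5 and C9, all three of which are destroyed in the step. C9 emerges as a ketone, so the methoxy centre would have to come from 1,2-reduction of a flexible ten-membered enone and methylation, with C8 epimerisable meanwhile. The strongly basic conditions would also test the product.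
- Comparison: structurally, the chosen plan takes C8/C9 from the chiral pool and sets C6/C7 while forming the ring, whereas A1 still lacks C9. Mechanistically both avoid end-to-end cyclisation and are stereospecific, the fragmentation for geometry, the sigmatropic shift for two stereocentres. In step count the bicycle should cost more before the key step and about the same after.

**Alternative 2:** The C1=C10 olefin is cut to an open chain with an aldehyde at C1 and a phosphonoacetate at C10. LiCl/DBU at high dilution would close the ring by intramolecular Horner–Wadsworth–Emmons reaction to the methyl enoate A2.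
- In favour: C14 arrives as the ester carbon. The E-enoate is the usual outcome for an α-substituted phosphonoacetate and is also the ring-cis olefin, so the 1(10) geometry is better secured than by the ketone Wittig of the chosen plan. C4=C5 with C15 can be carried from the start, which would remove steps 19, 22 and 26. On these points A2 is equal or better.
- Against: a ten-membered ring is closed end to end, with transannular strain and oligomers. The C10 carbanion is β to the C9 methoxy group, so E1cB loss of methoxide competes and endangers C9. All four stereocentres must be built on the open chain, and the ester must later be reduced and re-oxidised.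
- Comparison: A2 is stronger on olefin geometry and late-stage economy. The chosen plan is stronger on ring formation (contraction instead of closure), on making C6/C7 in the ring-forming step, and on avoiding a carbanion next to C9. Total step counts should be similar.

**Alternative 3:** The doubly allylic C2–C3 bond is cut to an allylic phenyl sulfone at C2 and an allylic bromide at C3. KHMDS at high dilution would give the sulfone carbanion, which displaces bromide to give A3; the C2 centre is temporary.
- In favour: the bond formed is remote from the stereocentres. Sulfone anions are compatible with silyl and PMB ethers. Both olefins with C14 and C15 oxygenation are in place beforehand, so no alkyne chemistry and no late coupling are needed; on this count it is the better plan.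
- Against: it is again an end-to-end ten-membered closure, with SN2′ attack at C5 and intermolecular alkylation as competitors. The sulfone must then be removed reductively at an allylic position, where transposition or scrambling of C1=C10 and loss of the allylic C14–O bond are possible. Four kinds of protecting group must be told apart, and C6/C7 again need acyclic stereocontrol.
- Comparison: the mechanisms are equally well established. The chosen plan is better on ring formation and stereocentre economy; A3 is better at C15 but pays with an extra desulfonylation step.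

Key step: step 18

## Route

Step 1
Reactants: 1 diethyl L-tartrate [diethyl (2R,3R)-2,3-dihydroxybutanedioate]
Product: 3 diethyl (2R,3R)-2-hydroxy-3-methoxybutanedioate, via dibutylstannylene acetal 2 (not isolated)
Conditions: Bu2SnO, toluene, reflux (−H2O); then MeI, CsF, DMF, rt
Reagents that add atoms: iodomethane, CI
Why: Tin-mediated mono-O-alkylation of a 1,2-diol; the diol is C2-symmetric, so either oxygen gives the same mono-ether, and the stannylene stops after one alkylation. No stereocentre is touched.

Step 2
Reactants: 3 diethyl (2R,3R)-2-hydroxy-3-methoxybutanedioate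
Product: 4 ethyl (2R,3S)-3,4-dihydroxy-2-methoxybutanoate
Conditions: BH3·SMe2, NaBH4 (5 mol %), THF, 0 °C → rt; MeOH
Reagents that add atoms: none
Why: Hydroxyl-directed borane reduction of an α-hydroxy ester: boron bound to the C8 hydroxyl delivers hydride only to the neighbouring ester (C7), which tells the two tartrate termini apart; the ester next to the methoxy group stays.

Step 3
Reactants: 4 ethyl (2R,3S)-3,4-dihydroxy-2-methoxybutanoate
Product: 5 ethyl (2R,3S)-3,4-bis(tert-butyldimethylsilyloxy)-2-methoxybutanoate
Conditions: TBSCl, imidazole, DMF, 0 °C → rt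
Reagents that add atoms: tert-butyldimethylsilyl chloride, CC(C)(C)[Si](C)(C)Cl
Why: Imidazole-promoted silylation of both hydroxyls prevents γ-lactonisation of 4; the primary TBS ether can later be removed selectively, and the secondary one survives removal of the THP group.

Step 4
Reactants: 5 ethyl (2R,3S)-3,4-bis(tert-butyldimethylsilyloxy)-2-methoxybutanoate
Product: 6 (3R,4S)-4,5-bis(tert-butyldimethylsilyloxy)-2-ethoxy-3-methoxypent-1-ene
Conditions: Cp2TiMe2, toluene, 70 °C, dark
Reagents that add atoms: dimethyltitanocene Cp2TiMe2, [CH3-].[CH3-].[Ti+4].c1cc[cH-]c1.c1cc[cH-]c1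
Why: Petasis methylenation of the ester carbonyl by the titanium methylidene supplies C14 without base, so the α-stereocentre C9 is not epimerised.

Step 5
Reactants: 6 (3R,4S)-4,5-bis(tert-butyldimethylsilyloxy)-2-ethoxy-3-methoxypent-1-ene
Product: 7 (3R,4S)-4,5-bis(tert-butyldimethylsilyloxy)-1-hydroxy-3-methoxypentan-2-one
Conditions: OsO4 (2 mol %), NMO, acetone–H2O, 0 °C → rt
Reagents that add atoms: osmium tetroxide, O=[Os](=O)(=O)=O; N-methylmorpholine N-oxide, C[N+]1([O-])CCOCC1
Why: Catalytic dihydroxylation of the electron-rich enol ether gives a hemiketal that loses ethanol, leaving C10 as the ketone and C14 as CH2OH.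

Step 6
Reactants: 7 (3R,4S)-4,5-bis(tert-butyldimethylsilyloxy)-1-hydroxy-3-methoxypentan-2-one
Product: 8 (3R,4S)-4,5-bis(tert-butyldimethylsilyloxy)-1-(tert-butyldiphenylsilyloxy)-3-methoxypentan-2-one
Conditions: TBDPSCl, imidazole, CH2Cl2, 0 °C
Reagents that add atoms: tert-butyl(chloro)diphenylsilane, CC(C)(C)[Si](Cl)(c1ccccc1)c1ccccc1
Why: Silylation of the primary hydroxyl under mild base avoids enolisation of the α-hydroxy ketone; the bulky, weakly coordinating silyl ether is chosen to steer the olefination in step 9.

Step 7
Reactants: 9 2-(prop-2-yn-1-yloxy)oxane; 10 1-bromo-3-chloropropane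
Product: 12 2-[(6-chlorohex-2-yn-1-yl)oxy]oxane, via lithium acetylide 11 (not isolated)
Conditions: n-BuLi, THF, −78 °C; then 10, DMPU, −78 °C → rt
Reagents that add atoms: none
Why: SN2 alkylation of the lithium acetylide at the bromide end of the dihalide (bromide reacts far faster than chloride) assembles C1–C6 with O6 protected.

Step 8
Reactants: 12 2-[(6-chlorohex-2-yn-1-yl)oxy]oxane
Product: 14 [6-(oxan-2-yloxy)hex-4-yn-1-yl]triphenylphosphonium iodide, via alkyl iodide 13 (not isolated)
Conditions: NaI, PPh3, NaHCO3, MeCN, reflux
Reagents that add atoms: triphenylphosphine, c1ccc(cc1)P(c1ccccc1)c1ccccc1; sodium iodide, [Na+].[I-]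
Why: Finkelstein exchange in the flask followed by SN2 quaternisation of the phosphine; bicarbonate keeps the acetal intact.

Step 9
Reactants: 8 (3R,4S)-4,5-bis(tert-butyldimethylsilyloxy)-1-(tert-butyldiphenylsilyloxy)-3-methoxypentan-2-one; 14 [6-(oxan-2-yloxy)hex-4-yn-1-yl]triphenylphosphonium iodide
Product: 16 (8S,9S,1(10)Z)-olefin C7H2(OTBS)–C8H(OTBS)–C9H(OMe)–C10(C14H2OTBDPS)=C1H–C2H2–C3H2–C4≡C5–C6H2–OTHP, via phosphonium ylide 15 (not isolated)
Conditions: NaHMDS, THF, −78 → 0 °C; then 8, −78 °C → rt
Reagents that add atoms: none
Why: Wittig olefination of an α-alkoxy ketone with a non-stabilised ylide under lithium-free conditions is expected to place the new chain cis to the alkoxy-bearing carbon C9 and trans to the bulky silyloxymethyl arm, giving the 1(10)Z olefin that later becomes the E-enal; low temperature limits enolisation, so C8/C9 are kept.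

Step 10
Reactants: 16 the 1(10)Z olefin from step 9
Product: 17 (8S,9S)-C7 primary alcohol HOC7H2–C8H(OTBS)–C9H(OMe)–C10(C14H2OTBDPS)=C1H–(CH2)2–C≡C–CH2OTHP
Conditions: HF·pyridine, pyridine, THF, 0 °C
Reagents that add atoms: none
Why: Buffered fluoride cleaves the primary TBS ether much faster than the secondary TBS or the primary TBDPS ether, and the acetal survives the buffered medium.

Step 11
Reactants: 17 the C7 primary alcohol
Product: 18 C7 aldehyde OHC7–C8H(OTBS)–C9H(OMe)–C10(C14H2OTBDPS)=C1H–(CH2)2–C≡C–CH2OTHP (8R,9S by CIP; geometry unchanged)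
Conditions: Dess–Martin periodinane, NaHCO3, CH2Cl2, 0 °C → rt
Reagents that add atoms: none
Why: Dess–Martin oxidation under bicarbonate gives the α-silyloxy aldehyde without epimerising C8 or eliminating the β-methoxy group; it is used crude.

Step 12
Reactants: 19 triethyl phosphonoacetate
Product: 21 ethyl 2-(diethoxyphosphoryl)acrylate, via hydroxymethyl adduct 20 (not isolated)
Conditions: (CH2O)n, piperidine (cat.), MeOH, reflux; then TsOH (cat.), toluene, reflux (−H2O)
Reagents that add atoms: paraformaldehyde (as formaldehyde), C=O
Why: Amine-catalysed Knoevenagel-type hydroxymethylation of the active methylene followed by acid-catalysed dehydration, a standard preparation of this acrylate; it brings in the carbon that becomes C12.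

Step 13
Reactants: 18 the C7 aldehyde; 21 ethyl 2-(diethoxyphosphoryl)acrylate
Product: 23 (8S,9S)-ethyl enoate EtO2C13–C11(C12H2OPMB)=C7H–C8H(OTBS)–C9H(OMe)–C10(C14H2OTBDPS)=C1H–(CH2)2–C≡C–CH2OTHP with the ester trans to C8, via sodium phosphonate carbanion 22 (not isolated)
Conditions: 4-MeOC6H4CH2OH, NaH, THF, 0 °C; 21; then 18, −78 → 0 °C
Reagents that add atoms: 4-methoxybenzyl alcohol, COc1ccc(CO)cc1
Why: Tandem oxa-Michael/Horner–Wadsworth–Emmons reaction: the alkoxide adds to 21 to give carbanion 22, which olefinates 18. α-Substituted phosphonoacetates give the E-enoate, so C8 ends cis to CH2OPMB (C12) and trans to the ester carbon (C13); a slight deficit of NaH leaves no free alkoxide to attack the aldehyde.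

Step 14
Reactants: 23 the ethyl enoate
Product: 24 (8S,9S)-allylic alcohol HOC13H2–C11(C12H2OPMB)=C7H–C8H(OTBS)–C9H(OMe)–C10(C14H2OTBDPS)=C1H–(CH2)2–C≡C–CH2OTHP
Conditions: i-Bu2AlH, CH2Cl2, −78 °C; Rochelle salt
Reagents that add atoms: none
Why: 1,2-Reduction of the enoate by the aluminium hydride at low temperature; ethers, acetal and alkyne are inert.

Step 15
Reactants: 24 the allylic alcohol
Product: 25 (8S,9S)-allylic chloride ClC13H2–C11(C12H2OPMB)=C7H–C8H(OTBS)–C9H(OMe)–C10(C14H2OTBDPS)=C1H–(CH2)2–C≡C–CH2OTHP
Conditions: NCS, Me2S, CH2Cl2, −20 → 0 °C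
Reagents that add atoms: N-chlorosuccinimide, O=C1CCC(=O)N1Cl
Why: Corey–Kim chlorination: chloride displaces the alkoxysulfonium group by SN2 at the primary carbon, without allylic transposition and under near-neutral conditions that spare the acetal and silyl ethers.

Step 16
Reactants: 25 the allylic chloride
Product: 26 (8S,9S)-hydroxy chloride ClC13H2–C11(C12H2OPMB)=C7H–C8H(OTBS)–C9H(OMe)–C10(C14H2OTBDPS)=C1H–(CH2)2–C≡C–C6H2OH
Conditions: PPTS, MeOH, rt
Reagents that add atoms: none
Why: Mild acid-catalysed transacetalisation removes the THP group; the secondary TBS, TBDPS and PMB ethers and the primary allylic chloride are stable to this acid at room temperature.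

Step 17
Reactants: 26 the hydroxy chloride
Product: 28 (8S,9S)-thirteen-membered propargyl allyl ether with ring C8(OTBS)–C7H=C11(C12H2OPMB)–C13H2–O–C6H2–C5≡C4–C3H2–C2H2–C1H=C10(C14H2OTBDPS)–C9(OMe); C8 trans to C13; C2 cis to C9, via sodium alkoxide 27 (not isolated)
Conditions: NaH, Bu4NI (cat.), THF, reflux, slow addition (final 2 mM)
Reagents that add atoms: none
Why: Intramolecular Williamson etherification: the primary propargylic alkoxide displaces the primary allylic chloride by SN2 under high dilution; the alkyne and two olefins restrict the chain and favour closure of the thirteen-membered ring. No stereocentre is formed.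

Step 18
Reactants: 28 the thirteen-membered propargyl allyl ether
Product: 30 (6S,7S,8S,9S)-ten-membered cyclodec-1(10)-en-4-yn-6-ol with C7 bearing C11(=C13H2)–C12H2OPMB; C8 OTBS; C9 OMe; C10 bearing C14H2OTBDPS, via C6-lithiated ether 29 (not isolated)
Conditions: n-BuLi, THF–pentane, −78 °C; AcOH
Reagents that add atoms: none
Why: n-BuLi removes a proton from C6, the most acidic C–H because it is flanked by the ether oxygen and the alkyne, giving the α-oxy propargyl-lithium 29. The carbanion bonds to C7 while the O–C13 bond breaks in a concerted suprafacial [2,3]-sigmatropic shift through a five-membered envelope (C6, O, C13, C11, C7); the closest known reaction type is the [2,3]-Wittig ring contraction of macrocyclic propargyl allyl ethers to ten-membered and larger carbocycles. The ten-membered carbocycle C1–C10 is the only ring formed and it arises by contraction of the thirteen-membered ether, a transannular bond formation that needs no dilution control. C6 and C7 are set together: the E olefin (C8 trans to C13), with the alkynyl group exo on the envelope, translates into the anti C6/C7 pair that a trans-fused lactone requires. Which face of C7 is attacked, and hence the 6S,7S sense relative to C8/C9, is decided by the ring conformation around the C8 silyloxy and C9 methoxy groups, through which the chain leads to the carbanion. Site selectivity for C6–H over the allylic C13–H and the benzylic C–H of the PMB ether follows from the acidity order at −78 °C, and the low temperature also suppresses the [1,2]-shift. The alkoxide is protonated cold; the alkyne remains as the precursor of C4=C5, and C12 is already at the alcohol level needed for the lactone.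

Step 19
Reactants: 30 the ten-membered cyclodecenynol
Product: 31 C4-triethylsilyl diene: ring-cis C4(SiEt3)=C5H olefin with Si trans to C6; C6–OH free; other groups and stereocentres as in 30
Conditions: PtCl2 (5 mol %), XPhos (10 mol %), Et3SiH, THF, 50 °C
Reagents that add atoms: triethylsilane, CC[SiH](CC)CC
Why: Platinum-catalysed hydrosilylation of propargylic alcohols with this ligand puts silicon on the alkyne carbon distal to the carbinol (C4) and hydrogen on C5. Syn addition across the cycloalkyne gives the ring-cis C4=C5 olefin with silicon where C15 will stand; the hindered olefins react much more slowly.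

Step 20
Reactants: 31 the C4-triethylsilyl diene
Product: 32 diol with C6–OH and C12–OH free; C4–SiEt3; C8 OTBS; C14 OTBDPS
Conditions: DDQ, CH2Cl2–pH 7 buffer, 0 °C
Reagents that add atoms: none
Why: Oxidative cleavage of the PMB ether in wet solvent; silyl ethers and the vinylsilane are inert, and water prevents acetal formation with O6.

Step 21
Reactants: 32 the C6/C12 diol
Product: 34 trans-fused 6,12-lactone (α-methylene-γ-butyrolactone) with C4–SiEt3; C8 OTBS; C14 OTBDPS, via lactol 33 (not isolated)
Conditions: TEMPO (20 mol %), PhI(OAc)2, CH2Cl2, rt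
Reagents that add atoms: none
Why: Oxidative lactonisation of a 1,4-diol: the primary allylic alcohol is oxidised to the enal, which C6–OH traps as lactol 33, and this is oxidised on to the lactone. The silyl ether on O8 excludes closure onto C8, and the trans fusion follows from the C6/C7 configuration.

Step 22
Reactants: 34 the silyl lactone
Product: 35 C4-iodo lactone: ring-cis C4(I)=C5H with iodine trans to C6; C8 OTBS; C14 OTBDPS
Conditions: NIS, 2,6-lutidine, (CF3)2CHOH, 0 °C
Reagents that add atoms: N-iodosuccinimide, O=C1CCC(=O)N1I
Why: Electrophilic ipso-iododesilylation of the vinylsilane in hexafluoroisopropanol proceeds with retention of olefin geometry. The electron-poor methylene lactone does not react, and the PMB ring, which could be iodinated, has already been removed.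

Step 23
Reactants: 35 the C4-iodo lactone
Product: 36 iodo lactone diol with C8–OH and C14–OH free
Conditions: HF·pyridine, THF, 0 °C → rt
Reagents that add atoms: none
Why: Fluoride cleaves both silyl ethers in one operation; the acidic medium avoids base-induced migration of the lactone to O8.

Step 24
Reactants: 36 the iodo lactone diol
Product: 37 iodo lactone enal with C14 formyl trans to C2 and C8–OH free
Conditions: MnO2, CH2Cl2, rt
Reagents that add atoms: none
Why: MnO2 oxidises only the allylic primary alcohol; the secondary C8 hydroxyl is not allylic and stays. The olefin geometry is kept, and it is also that of the more stable enal.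

Step 25
Reactants: 37 the iodo lactone enal
Product: 38 C8 methacrylate of the iodo lactone enal
Conditions: methacrylic anhydride, Et3N, DMAP (cat.), CH2Cl2, 0 °C → rt
Reagents that add atoms: methacrylic anhydride, CC(=C)C(=O)OC(=O)C(C)=C
Why: DMAP-catalysed acylation of the remaining secondary alcohol; mild base and short contact time limit translactonisation.

Step 26
Reactants: 38 the C8 methacrylate iodide
Product: 39 target CNP0114830.1 [(6R,7S,8S,9S)-14-oxo-15-hydroxy-9-methoxy-8-methacryloyloxy-germacra-1(10),4,11(13)-trien-12,6-olide]
Conditions: Bu3SnCH2OH, Pd(PPh3)4 (10 mol %), toluene, 80 °C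
Reagents that add atoms: (tributylstannyl)methanol, CCCC[Sn](CO)(CCCC)CCCC
Why: Stille coupling of the vinyl iodide with the hydroxymethylstannane installs C15 with retention of geometry under neutral conditions. C15–OH therefore needs no protecting group and is never present while C14 is being oxidised.

## Compound list

1 | diethyl L-tartrate | CCOC(=O)[C@H](O)[C@@H](O)C(=O)OCC | starting material
2 | diethyl (4R,5R)-2,2-dibutyl-1,3,2-dioxastannolane-4,5-dicarboxylate | CCOC(=O)[C@@H]1O[Sn](CCCC)(CCCC)O[C@H]1C(=O)OCC | intermediate
3 | diethyl (2R,3R)-2-hydroxy-3-methoxybutanedioate | CCOC(=O)[C@H](O)[C@@H](OC)C(=O)OCC | intermediate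
4 | ethyl (2R,3S)-3,4-dihydroxy-2-methoxybutanoate | OC[C@H](O)[C@@H](OC)C(=O)OCC | intermediate
5 | ethyl (2R,3S)-3,4-bis(tert-butyldimethylsilyloxy)-2-methoxybutanoate | CC(C)(C)[Si](C)(C)OC[C@H](O[Si](C)(C)C(C)(C)C)[C@@H](OC)C(=O)OCC | intermediate
6 | (3R,4S)-4,5-bis(tert-butyldimethylsilyloxy)-2-ethoxy-3-methoxypent-1-ene | CC(C)(C)[Si](C)(C)OC[C@H](O[Si](C)(C)C(C)(C)C)[C@@H](OC)C(=C)OCC | intermediate
7 | (3R,4S)-4,5-bis(tert-butyldimethylsilyloxy)-1-hydroxy-3-methoxypentan-2-one | CC(C)(C)[Si](C)(C)OC[C@H](O[Si](C)(C)C(C)(C)C)[C@@H](OC)C(=O)CO | intermediate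
8 | (3R,4S)-4,5-bis(tert-butyldimethylsilyloxy)-1-(tert-butyldiphenylsilyloxy)-3-methoxypentan-2-one | CC(C)(C)[Si](C)(C)OC[C@H](O[Si](C)(C)C(C)(C)C)[C@@H](OC)C(=O)CO[Si](c1ccccc1)(c1ccccc1)C(C)(C)C | intermediate
9 | 2-(prop-2-yn-1-yloxy)oxane | C#CCOC1CCCCO1 | starting material
10 | 1-bromo-3-chloropropane | ClCCCBr | starting material
11 | lithium acetylide of 9 | [Li]C#CCOC1CCCCO1 | intermediate
12 | 2-[(6-chlorohex-2-yn-1-yl)oxy]oxane | ClCCCC#CCOC1CCCCO1 | intermediate
13 | 2-[(6-iodohex-2-yn-1-yl)oxy]oxane | ICCCC#CCOC1CCCCO1 | intermediate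
14 | [6-(oxan-2-yloxy)hex-4-yn-1-yl]triphenylphosphonium iodide | [I-].O(CC#CCCC[P+](c1ccccc1)(c1ccccc1)c1ccccc1)C1CCCCO1 | intermediate
15 | [6-(oxan-2-yloxy)hex-4-yn-1-ylidene]triphenylphosphorane | O(CC#CCCC=P(c1ccccc1)(c1ccccc1)c1ccccc1)C1CCCCO1 | intermediate
16 | (8S,9S,1(10)Z)-olefin; C7 and C8 OTBS; C9 OMe; C14 OTBDPS; C6 OTHP | CC(C)(C)[Si](C)(C)OC[C@H](O[Si](C)(C)C(C)(C)C)[C@@H](OC)/C(CO[Si](c1ccccc1)(c1ccccc1)C(C)(C)C)=C\CCC#CCOC1CCCCO1 | intermediate
17 | C7 primary alcohol of 16 | OC[C@H](O[Si](C)(C)C(C)(C)C)[C@@H](OC)/C(CO[Si](c1ccccc1)(c1ccccc1)C(C)(C)C)=C\CCC#CCOC1CCCCO1 | intermediate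
18 | C7 aldehyde | O=C[C@H](O[Si](C)(C)C(C)(C)C)[C@@H](OC)/C(CO[Si](c1ccccc1)(c1ccccc1)C(C)(C)C)=C\CCC#CCOC1CCCCO1 | intermediate
19 | triethyl phosphonoacetate | CCOC(=O)CP(=O)(OCC)OCC | starting material
20 | ethyl 2-(diethoxyphosphoryl)-3-hydroxypropanoate | CCOC(=O)C(CO)P(=O)(OCC)OCC | intermediate
21 | ethyl 2-(diethoxyphosphoryl)acrylate | CCOC(=O)C(=C)P(=O)(OCC)OCC | intermediate
22 | sodium salt of ethyl 2-(diethoxyphosphoryl)-3-[(4-methoxybenzyl)oxy]propanoate | [Na+].CCOC(=O)[C-](COCc1ccc(OC)cc1)P(=O)(OCC)OCC | intermediate
23 | (8S,9S)-ethyl enoate; ester (C13) trans to C8; C12 OPMB | CCOC(=O)/C(COCc1ccc(OC)cc1)=C/[C@H](O[Si](C)(C)C(C)(C)C)[C@@H](OC)/C(CO[Si](c1ccccc1)(c1ccccc1)C(C)(C)C)=C\CCC#CCOC1CCCCO1 | intermediate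
24 | (8S,9S)-C13 allylic alcohol | OC/C(COCc1ccc(OC)cc1)=C/[C@H](O[Si](C)(C)C(C)(C)C)[C@@H](OC)/C(CO[Si](c1ccccc1)(c1ccccc1)C(C)(C)C)=C\CCC#CCOC1CCCCO1 | intermediate
25 | (8S,9S)-C13 allylic chloride; C6 OTHP | ClC/C(COCc1ccc(OC)cc1)=C/[C@H](O[Si](C)(C)C(C)(C)C)[C@@H](OC)/C(CO[Si](c1ccccc1)(c1ccccc1)C(C)(C)C)=C\CCC#CCOC1CCCCO1 | intermediate
26 | (8S,9S)-C13 chloride with free C6 hydroxyl | ClC/C(COCc1ccc(OC)cc1)=C/[C@H](O[Si](C)(C)C(C)(C)C)[C@@H](OC)/C(CO[Si](c1ccccc1)(c1ccccc1)C(C)(C)C)=C\CCC#CCO | intermediate
27 | sodium alkoxide of 26 | ClC/C(COCc1ccc(OC)cc1)=C/[C@H](O[Si](C)(C)C(C)(C)C)[C@@H](OC)/C(CO[Si](c1ccccc1)(c1ccccc1)C(C)(C)C)=C\CCC#CC[O-].[Na+] | intermediate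
28 | (8S,9S)-thirteen-membered propargyl allyl ether | CC(C)(C)[Si](C)(C)O[C@H]1/C=C(\COCc2ccc(OC)cc2)COCC#CCC/C=C(/CO[Si](c3ccccc3)(c4ccccc4)C(C)(C)C)[C@@H]1OC | intermediate
29 | C6-lithiated derivative of 28 | CC(C)(C)[Si](C)(C)O[C@H]1/C=C(\COCc2ccc(OC)cc2)COC([Li])C#CCC/C=C(/CO[Si](c3ccccc3)(c4ccccc4)C(C)(C)C)[C@@H]1OC | intermediate
30 | (6S,7S,8S,9S)-ten-membered cyclodecenynol | CC(C)(C)[Si](C)(C)O[C@H]1[C@@H](C(=C)COCc2ccc(OC)cc2)[C@H](O)C#CCC/C=C(/CO[Si](c3ccccc3)(c4ccccc4)C(C)(C)C)[C@@H]1OC | intermediate
31 | C4-triethylsilyl diene; C6–OH free | CC(C)(C)[Si](C)(C)O[C@H]1[C@@H](C(=C)COCc2ccc(OC)cc2)[C@H](O)/C=C(/[Si](CC)(CC)CC)CC/C=C(/CO[Si](c3ccccc3)(c4ccccc4)C(C)(C)C)[C@@H]1OC | intermediate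
32 | C6/C12 diol | CC(C)(C)[Si](C)(C)O[C@H]1[C@@H](C(=C)CO)[C@H](O)/C=C(/[Si](CC)(CC)CC)CC/C=C(/CO[Si](c2ccccc2)(c3ccccc3)C(C)(C)C)[C@@H]1OC | intermediate
33 | C12 lactol | CC(C)(C)[Si](C)(C)O[C@H]1[C@H]2C(=C)C(O)O[C@@H]2/C=C(/[Si](CC)(CC)CC)CC/C=C(/CO[Si](c3ccccc3)(c4ccccc4)C(C)(C)C)[C@@H]1OC | intermediate
34 | trans-fused 6,12-lactone; C4–SiEt3 | CC(C)(C)[Si](C)(C)O[C@H]1[C@H]2C(=C)C(=O)O[C@@H]2/C=C(/[Si](CC)(CC)CC)CC/C=C(/CO[Si](c3ccccc3)(c4ccccc4)C(C)(C)C)[C@@H]1OC | intermediate
35 | C4-iodo lactone; C8 OTBS; C14 OTBDPS | CC(C)(C)[Si](C)(C)O[C@H]1[C@H]2C(=C)C(=O)O[C@@H]2/C=C(/I)CC/C=C(/CO[Si](c3ccccc3)(c4ccccc4)C(C)(C)C)[C@@H]1OC | intermediate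
36 | iodo lactone C8/C14 diol | O[C@H]1[C@H]2C(=C)C(=O)O[C@@H]2/C=C(/I)CC/C=C(/CO)[C@@H]1OC | intermediate
37 | iodo lactone enal; C8–OH free | O[C@H]1[C@H]2C(=C)C(=O)O[C@@H]2/C=C(/I)CC/C=C(/C=O)[C@@H]1OC | intermediate
38 | C8 methacrylate of the iodo lactone enal | C=C(C)C(=O)O[C@H]1[C@H]2C(=C)C(=O)O[C@@H]2/C=C(/I)CC/C=C(/C=O)[C@@H]1OC | intermediate
39 | CNP0114830.1 | C=C(C)C(=O)O[C@H]1[C@H]2C(=C)C(=O)O[C@@H]2/C=C(/CO)CC/C=C(/C=O)[C@@H]1OC | target

## Step count and least certain steps

Total: 26 steps. Longest linear sequence: 23 steps (steps 1–6, 9–11 and 13–26 from 1); the side branches are steps 7–8 and step 12.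

**Step 18 (key step).** The most likely failure is insufficient discrimination between the two faces of C7. The E olefin secures the anti C6/C7 relationship, but the 6S,7S sense must come from the ring. An open-chain model, with C8–H eclipsing the olefin and the C8–O bond anti to the incoming carbanion, would point to the opposite face, so the ring has to override it; a minor [1,2]-shift is a second risk. A chiral lithium amide can be tried as reinforcement.
Fallback: from 26, MnO2 in CH2Cl2 would oxidise the propargylic alcohol to the chloro ynal F1. CrCl2 with catalytic NaI in THF–DMF at high dilution would then convert the allylic chloride into an allylchromium species that adds through its γ-carbon C7 to the C6 aldehyde in a six-membered chair (intramolecular Nozaki–Hiyama allylation). This forms the same C6–C7 bond by a different transition state and returns to the route at 30.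

**Step 9.** The most likely failure is loss of geometric control, because both flanks of the ketone are oxygenated and the chain may also settle cis to C14; enolisation of the hindered ketone by the basic ylide is a second risk.
Fallback: from 7, the sodium alkoxide (NaHMDS) would be treated with ylide 15 to give the allylic alcohol F2 as an olefin mixture. MnO2 oxidation and iodine-catalysed equilibration under light should converge both isomers on the conjugated E-enal F3 (formyl trans to C2), by thermodynamic instead of kinetic control. NaBH4/CeCl3 would give the allylic alcohol F4, and TBDPSCl/imidazole returns to the route at 16.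

**Step 19.** The most likely failure is erosion of regiocontrol (silicon on C5) or sluggish addition on the strained, hindered cycloalkyne, with silylation of the free hydroxyl as a side process.
Fallback: from 30, Cp2Zr(H)Cl (3 equiv, the first consumed by the hydroxyl) in THF should add H–Zr syn with zirconium on the less hindered C4, and iodine would give the iodo alcohol F5. DDQ would then give the iodo diol F6, and TEMPO/PhI(OAc)2 lactonisation returns to the route at 35, replacing steps 19–22.

**Step 26.** The most likely failure is slow transfer of the hydroxymethyl group (competing butyl transfer or protodeiodination) while the enal, methacrylate and methylene lactone degrade at the temperature required.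
Fallback: from 35, which has no aldehyde or free hydroxyl, CrCl2 with catalytic NiCl2 and paraformaldehyde in DMF (Nozaki–Hiyama–Kishi hydroxymethylation) would give the C15 alcohol F7. 4-Methoxybenzyl trichloroacetimidate with catalytic acid would give the PMB ether F8; HF·pyridine the diol F9; MnO2 the enal F10; methacrylic anhydride the ester F11. DDQ in wet CH2Cl2 would then release C15–OH and reach 39.

## Further compounds

F1 | step 18 | chloro ynal: C6 aldehyde of 26 | ClC/C(COCc1ccc(OC)cc1)=C/[C@H](O[Si](C)(C)C(C)(C)C)[C@@H](OC)/C(CO[Si](c1ccccc1)(c1ccccc1)C(C)(C)C)=C\CCC#CC=O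
F2 | step 9 | C14 allylic alcohol from 7 and 15, 1(10) olefin mixture | CC(C)(C)[Si](C)(C)OC[C@H](O[Si](C)(C)C(C)(C)C)[C@@H](OC)C(CO)=CCCC#CCOC1CCCCO1
F3 | step 9 | E-enal with C14 formyl trans to C2 | CC(C)(C)[Si](C)(C)OC[C@H](O[Si](C)(C)C(C)(C)C)[C@@H](OC)/C(C=O)=C\CCC#CCOC1CCCCO1
F4 | step 9 | C14 allylic alcohol with C2 cis to C9 | CC(C)(C)[Si](C)(C)OC[C@H](O[Si](C)(C)C(C)(C)C)[C@@H](OC)/C(CO)=C\CCC#CCOC1CCCCO1
F5 | step 19 | C4-iodo analogue of 31 with C6–OH free and C12 OPMB | CC(C)(C)[Si](C)(C)O[C@H]1[C@@H](C(=C)COCc2ccc(OC)cc2)[C@H](O)/C=C(/I)CC/C=C(/CO[Si](c3ccccc3)(c4ccccc4)C(C)(C)C)[C@@H]1OC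
F6 | step 19 | C4-iodo C6/C12 diol | CC(C)(C)[Si](C)(C)O[C@H]1[C@@H](C(=C)CO)[C@H](O)/C=C(/I)CC/C=C(/CO[Si](c2ccccc2)(c3ccccc3)C(C)(C)C)[C@@H]1OC
F7 | step 26 | C15 alcohol of the silyl-protected lactone | CC(C)(C)[Si](C)(C)O[C@H]1[C@H]2C(=C)C(=O)O[C@@H]2/C=C(/CO)CC/C=C(/CO[Si](c3ccccc3)(c4ccccc4)C(C)(C)C)[C@@H]1OC
F8 | step 26 | C15 PMB ether of F7 | CC(C)(C)[Si](C)(C)O[C@H]1[C@H]2C(=C)C(=O)O[C@@H]2/C=C(/COCc3ccc(OC)cc3)CC/C=C(/CO[Si](c4ccccc4)(c5ccccc5)C(C)(C)C)[C@@H]1OC
F9 | step 26 | C8/C14 diol with C15 OPMB | O[C@H]1[C@H]2C(=C)C(=O)O[C@@H]2/C=C(/COCc3ccc(OC)cc3)CC/C=C(/CO)[C@@H]1OC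
F10 | step 26 | C14 enal with C8–OH free and C15 OPMB | O[C@H]1[C@H]2C(=C)C(=O)O[C@@H]2/C=C(/COCc3ccc(OC)cc3)CC/C=C(/C=O)[C@@H]1OC
F11 | step 26 | C8 methacrylate with C15 OPMB | C=C(C)C(=O)O[C@H]1[C@H]2C(=C)C(=O)O[C@@H]2/C=C(/COCc3ccc(OC)cc3)CC/C=C(/C=O)[C@@H]1OC
A1 | alternative 1 | ten-membered C9 enone with C4=C5 and free C15 hydroxyl | COCO[C@H]1[C@@H](C(=C)COCc2ccc(OC)cc2)[C@H](OCc3ccc(OC)cc3)/C=C(/CO)CC/C=C(/COCc4ccc(OC)cc4)C1=O
A2 | alternative 2 | ten-membered ring with the C1=C10 methyl enoate | CC(C)(C)[Si](C)(C)O[C@H]1[C@@H](C(=C)COCc2ccc(OC)cc2)[C@H](OCc3ccc(OC)cc3)/C=C(/CO[Si](c4ccccc4)(c5ccccc5)C(C)(C)C)CC/C=C(/C(=O)OC)[C@@H]1OC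
A3 | alternative 3 | ten-membered ring with the C2 phenylsulfonyl group | CC(C)(C)[Si](C)(C)O[C@H]1[C@@H](C(=C)COCc2ccc(OC)cc2)[C@H](OCc3ccc(OC)cc3)/C=C(/CO[Si](c4ccccc4)(c5ccccc5)C(C)(C)C)C[C@H](S(=O)(=O)c6ccccc6)/C=C(/CO[Si](CC)(CC)CC)[C@@H]1OC
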